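## The problem

Compound 20 is a C25 apocarotenoid, (3S,5R,8R)-5,8-epoxy-5,8-dihydro-12'-apo-β-carotene-3,12'-diol. Carotenoid locants are used throughout: C1 carries the geminal methyl groups, C3 the hydroxyl, C5 the methyl-bearing ether carbon, C6=C7 is the ring alkene, C8 the ether methine, and C9 to C12' the chain.

Its bicycle is a cyclohexane (ring A) fused through C5–C6 to a 2,5-dihydrofuran (ring B), and C8 carries an all-E pentaene that ends in a primary allylic alcohol. The chain divides at C11=C12 into a C15 ring piece and the purchasable C10 dial 16, so chain building comes down to one olefination and one new double bond. Of the three stereocentres, C3 can be bought with actinol 1. C5 needs its oxygen trans to the C3 oxygen, which the ring does not reliably favour (an electrophile is expected to approach anti to the axial C1 methyl, on the face of the C3 oxygen), so it calls for reagent control. C8 lies across the ring oxygen from C5 with no neighbouring group to direct a reagent and is the hardest centre to control. It is also a doubly allylic ether carbon: acid ionises the C8–O bond and equilibrates the C8 epimers, and the polyene is sensitive to acid, light and oxygen, so C8 must be set stereospecifically without acid and never meet acid afterwards.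

The feature that opens the way is the C6=C7–C8 unit beside the C5 oxygen. Written as a C6=C7=C8 allene next to a C5 hydroxyl, it stores the C8 configuration as a chirality axis, because the allene holds H-8 and C9 above and below the plane in which the O–C8 bond forms. That axis can be drawn from a C5–C6 oxirane on a C7≡C8 alkyne, so one reagent-controlled epoxidation fixes C5 directly and C8 by relay.

## Retrosynthesis

**20 ⇒ 19 ⇒ 18.** The last two operations are functional-group changes: the O–Si bond of silyl ether 19 and the C12' carbonyl of aldehyde 18. The silyl group stays to the end because a free C3 hydroxyl would compete with the allylic alcohol when the phosphonium salt is made, and because fluoride removes it without acid. The forward steps must be basic or neutral.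

**18 ⇒ 15 + 16 (C11=C12).** Cutting this double bond gives phosphonium salt 15 (ylide 17) and the commercial symmetrical dial 16. Cuts at C9=C10 or C13=C14 would need partners that cannot be bought and would place the carbanion directly beside C8. The forward Wittig reaction must olefinate only one aldehyde of 16 (excess dial), deliver E at C11=C12 (the hindered 11Z isomer equilibrates on warming), and use the ylide before it can open ring B.

**15 ⇒ 13 (C11–P).** The salt comes from allylic alcohol 13 through bromide 14. The forward conversion has to avoid Brønsted acid, which rules out the usual PPh3·HBr route and points to an Appel bromination followed by quaternisation.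

**13 ⇒ 12 (O–C8, ring B).** This is the key cut. Opening the O–C8 bond gives α-hydroxyallene 12, which has one ring and one stereocentre fewer and carries the C8 information as an S-configured axis. Against ionic closures onto C8 (lactol reduction, allylic substitution), which pass through a C8 cation and leave the centre to thermodynamics, the allene closure is stereospecific. The forward reaction must add the C5 oxygen and the metal anti across C7=C8 and must not ionise the product.

**12 ⇒ 11 (C8–H made, C6–O broken).** The allene is drawn from alkynyl oxirane 11 by SN2′ delivery of hydride to C8. The axis needed here has H-8 on the face of the C5 methyl group, so hydride must enter anti to the C6–O bond. Aluminium hydrides such as iBu2AlH are not chosen: they bind the oxirane oxygen and are liable to pass hydride to C8 from that same face, which would give the other axis and, after the anti cyclisation, the C8 epimer. Palladium-catalysed formate hydrogenolysis is anti by mechanism (oxidative addition with inversion, hydride transfer from palladium with retention) and is used instead.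

**11 ⇒ 9 + 10 (C8–C9).** A Sonogashira cut gives terminal alkyne 9 and vinyl iodide 10, which already carries the E geometry of C9=C10. Coupling a complete C6 enynol to enol triflate 4 and epoxidising afterwards would be shorter, but the face of that epoxidation would be left to the ring, and so would both C5 and C8.

**9 ⇒ 8 ⇒ 7 (C7≡C8).** The alkyne carbon C8 is added to non-enolisable aldehyde 8 by Seyferth–Gilbert homologation, and 8 is the oxidation product of epoxy alcohol 7. Both steps must leave the tetrasubstituted oxirane alone, which neutral oxidation and carbonate in methanol should do.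

**7 ⇒ 6 (C5–O and C6–O).** The oxirane is placed by Sharpless epoxidation of allylic alcohol 6. This is the one point where an external chiral reagent decides the face, and it decides C5 and, through steps 9 and 10, C8.

**6 ⇒ 5 ⇒ 4 ⇒ 2 ⇒ 1 (C6–C7).** The hydroxymethyl carbon is introduced as an ester by carbonylation of enol triflate 4, made through enolate 3 from silylated actinol 2. Actinol 1 supplies ring A with C3 in the correct configuration, and its only enolisable position is the one needed.

## Roads not taken

**Alternative 1:** The cut is the C1–C6 bond of ring A. In the forward step Fe(acac)3 (trivalent iron) and PhSiH3 would transfer a hydrogen atom to the isopropenyl group of butenolide A2, and the tertiary C1 radical would add 6-exo to C6 to give the cis-fused saturated lactone A1.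
- Merits: the radical closure forms the quaternary C1 and ring A under mild, neutral conditions, and the C5 centre arrives already set in A2. As a ring-forming event it is probably more robust than a gold cyclisation on a hindered allene, and it needs neither an oxirane nor an allene.
- Weak points: A1 has neither the C6=C7 bond nor the C8 methine. The lactone would have to be dehydrogenated, the chain added to the carbonyl, and the lactol reduced through an oxocarbenium ion. That last step is acidic and leaves C8, the hardest centre, to weak 1,3-induction under the conditions that equilibrate it. A2 also needs its own asymmetric synthesis of C3 and C5, where the chosen plan buys C3.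
- Comparison: the chosen plan is less sure in its ring closure but ties C8 to a stereospecific event. That is the point this road leaves open.

**Alternative 2:** The cut removes C5–C6, C7–C8 and C8–O together. In the forward step ynone A4, Mo(CO)6 (zerovalent molybdenum) and CO would combine in a hetero-Pauson–Khand annulation to give silylated butenolide A3.
- Merits: two rings and three bonds form in one operation from an acyclic precursor. No plan here builds the bicycle more economically, and the chosen route needs nine steps before ring B exists even in masked form.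
- Weak points: the carbonyl partner is a methyl ketone and the new carbocycle is six-membered with a quaternary carbon next to the alkyne, both outside the range in which this annulation is dependable. A3 carries the C3 oxygen in the 3-epi configuration, so an inversion is needed. The C7 silyl group must be removed, and C8 is again a lactone carbonyl with the same unsolved reduction as in alternative 1.
- Comparison: this road is better in ring construction. The chosen plan sets against it a purchasable ring A with the right C3 and a direct answer to C8.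

**Alternative 3:** The cut is the O–C5 bond. In the forward step the trans vinyl oxirane A6 would rearrange under Cu(CF3COCHCOCF3)2 (divalent copper): the C7–O bond breaks, oxygen bonds to C5, and the alkene moves to C6–C7, giving furanoid ester A5.
- Merits: A5 is one reduction away from 13, the rearrangement wastes no atoms, and C8 is carried in from the oxirane with its C–O bond intact. If A6 were in hand this road would be shorter than the chosen one.
- Weak points: A6 would have to come from epoxidation of the C7=C8 bond alone, with control of site and face, in the presence of two other double bonds. The new centre is then the quaternary C5, formed at a tetrasubstituted alkene terminus beside the C1 methyl groups, and its configuration depends on which rotamer about C6–C7 reacts, with only the remote C3 group to bias it.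
- Comparison: the chosen plan is longer, but each stereocentre rests on a reagent-controlled or stereospecific step (tartrate for C5, anti hydrogenolysis and anti oxyauration for C8) rather than on two selectivities that cannot be predicted with confidence.

Key step: step 10

Assumption: (E)-3-iodobut-2-en-1-ol (10) is taken as a purchasable building block; where it is not stocked it is accessible from but-2-yn-1-ol by syn hydrometalation and iodinolysis.

## Route

Step 1
Reactants: 1 (4R,6R)-actinol
Product: 2 (4R,6R)-4-[(tert-butyldimethylsilyl)oxy]-2,2,6-trimethylcyclohexan-1-one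
Conditions: TBSCl, imidazole, DMF, rt
Reagents that add atoms: tert-butyldimethylsilyl chloride, CC(C)(C)[Si](C)(C)Cl
Why: Imidazole-promoted silylation of a secondary alcohol; the ketone and both stereocentres are untouched, and the silyl ether should survive every later step until fluoride removes it.

Step 2
Reactants: 2 (4R,6R)-4-[(tert-butyldimethylsilyl)oxy]-2,2,6-trimethylcyclohexan-1-one
Product: 4 (4R)-4-[(tert-butyldimethylsilyl)oxy]-2,6,6-trimethylcyclohex-1-en-1-yl trifluoromethanesulfonate, via lithium enolate 3 (not isolated)
Conditions: LiN(iPr)2, THF, −78 °C; then PhNTf2, −78 °C → rt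
Reagents that add atoms: N-phenylbis(trifluoromethanesulfonimide), O=S(=O)(N(c1ccccc1)S(=O)(=O)C(F)(F)F)C(F)(F)F
Why: Enol triflate formation; the ketone has one enolisable position (the other α-carbon is quaternary), so a single enolate forms and is trapped on oxygen. The methyl-bearing stereocentre is erased on purpose and the silyloxy centre is not affected.

Step 3
Reactants: 4 (4R)-4-[(tert-butyldimethylsilyl)oxy]-2,6,6-trimethylcyclohex-1-en-1-yl trifluoromethanesulfonate
Product: 5 methyl (4R)-4-[(tert-butyldimethylsilyl)oxy]-2,6,6-trimethylcyclohex-1-ene-1-carboxylate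
Conditions: Pd(OAc)2 (5 mol%), PPh3, CO (1 atm), MeOH, Et3N, DMF, 70 °C
Reagents that add atoms: carbon monoxide, [C-]#[O+]; methanol, CO
Why: Palladium-catalysed methoxycarbonylation of an enol triflate (oxidative addition, CO insertion, methanolysis) attaches C7 to C6; tetrasubstituted cyclohexenyl triflates are established substrates for this reaction.

Step 4
Reactants: 5 methyl (4R)-4-[(tert-butyldimethylsilyl)oxy]-2,6,6-trimethylcyclohex-1-ene-1-carboxylate
Product: 6 {(4R)-4-[(tert-butyldimethylsilyl)oxy]-2,6,6-trimethylcyclohex-1-en-1-yl}methanol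
Conditions: iBu2AlH, CH2Cl2, −78 → 0 °C; aqueous potassium sodium tartrate
Reagents that add atoms: none
Why: 1,2-Reduction of the conjugated ester to the allylic alcohol; the silyl ether and the tetrasubstituted alkene are inert to iBu2AlH at this temperature.

Step 5
Reactants: 6 {(4R)-4-[(tert-butyldimethylsilyl)oxy]-2,6,6-trimethylcyclohex-1-en-1-yl}methanol
Product: 7 {(1R,4S,6R)-4-[(tert-butyldimethylsilyl)oxy]-2,2,6-trimethyl-7-oxabicyclo[4.1.0]heptan-1-yl}methanol
Conditions: Ti(OiPr)4 (20 mol%), D-(−)-diethyl tartrate (24 mol%), t-BuOOH, 4 Å MS, CH2Cl2, −20 °C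
Reagents that add atoms: tert-butyl hydroperoxide, CC(C)(C)OO
Why: Sharpless asymmetric epoxidation; with the hydroxymethyl group drawn at the lower right, D-(−)-tartrate delivers oxygen from the upper face, which is the face opposite the silyloxy group. Reagent control thus sets C5 (R) and the oxirane carbon C6 together, whatever the ring's own preference.

Step 6
Reactants: 7 {(1R,4S,6R)-4-[(tert-butyldimethylsilyl)oxy]-2,2,6-trimethyl-7-oxabicyclo[4.1.0]heptan-1-yl}methanol
Product: 8 (1S,4S,6R)-4-[(tert-butyldimethylsilyl)oxy]-2,2,6-trimethyl-7-oxabicyclo[4.1.0]heptane-1-carbaldehyde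
Conditions: Pr4N[RuO4] (5 mol%), N-methylmorpholine N-oxide, 4 Å MS, CH2Cl2, rt
Reagents that add atoms: none
Why: Ley–Griffith oxidation of a primary alcohol under neutral conditions; the aldehyde has no α-hydrogen, so it cannot epimerise, and the oxirane should not open.

Step 7
Reactants: 8 (1S,4S,6R)-4-[(tert-butyldimethylsilyl)oxy]-2,2,6-trimethyl-7-oxabicyclo[4.1.0]heptane-1-carbaldehyde
Product: 9 (1R,4S,6R)-4-[(tert-butyldimethylsilyl)oxy]-1-ethynyl-2,2,6-trimethyl-7-oxabicyclo[4.1.0]heptane
Conditions: dimethyl (1-diazo-2-oxopropyl)phosphonate, K2CO3, MeOH, 0 °C → rt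
Reagents that add atoms: dimethyl (1-diazo-2-oxopropyl)phosphonate, CC(=O)C(=[N+]=[N-])P(=O)(OC)OC
Why: Seyferth–Gilbert homologation with the Ohira–Bestmann reagent: the diazomethylphosphonate anion adds to the non-enolisable aldehyde, and loss of phosphate and N2 with a 1,2-shift gives the terminal alkyne (C8). No stereocentre takes part.

Step 8
Reactants: 9 (1R,4S,6R)-4-[(tert-butyldimethylsilyl)oxy]-1-ethynyl-2,2,6-trimethyl-7-oxabicyclo[4.1.0]heptane; 10 (E)-3-iodobut-2-en-1-ol
Product: 11 (2E)-5-{(1R,4S,6R)-4-[(tert-butyldimethylsilyl)oxy]-2,2,6-trimethyl-7-oxabicyclo[4.1.0]heptan-1-yl}-3-methylpent-2-en-4-yn-1-ol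
Conditions: Pd(PPh3)4 (5 mol%), CuI (10 mol%), iPr2NH, THF, rt
Reagents that add atoms: none
Why: Sonogashira coupling of a terminal alkyne with a vinyl iodide forms C8–C9 with retention of the E geometry; the oxirane, the free alcohol and the silyl ether are inert to these conditions.

Step 9
Reactants: 11 (2E)-5-{(1R,4S,6R)-4-[(tert-butyldimethylsilyl)oxy]-2,2,6-trimethyl-7-oxabicyclo[4.1.0]heptan-1-yl}-3-methylpent-2-en-4-yn-1-ol
Product: 12 (2E)-5-{(2R,4S)-4-[(tert-butyldimethylsilyl)oxy]-2-hydroxy-2,6,6-trimethylcyclohexylidene}-3-methylpenta-2,4-dien-1-ol with S-configured allene axis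
Conditions: Pd2(dba)3·CHCl3 (2.5 mol%), n-Bu3P (5 mol%), HCO2H, Et3N, 1,4-dioxane, rt
Reagents that add atoms: none
Why: Palladium-catalysed formate hydrogenolysis of an alkynyl oxirane to an α-allenic alcohol: zerovalent palladium attacks C8 anti to the breaking C6–O bond (SN2′ oxidative addition), formate loses CO2, and hydride passes from palladium to C8 with retention. H-8 therefore ends on the face of the C5 methyl group and C9 on the face of the C5 oxygen (S axis), while C5 keeps its configuration because its C–O bond is not broken.

Step 10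
Reactants: 12 (2E)-5-{(2R,4S)-4-[(tert-butyldimethylsilyl)oxy]-2-hydroxy-2,6,6-trimethylcyclohexylidene}-3-methylpenta-2,4-dien-1-ol with S-configured allene axis
Product: 13 (2E)-3-{(2R,6S,7aR)-6-[(tert-butyldimethylsilyl)oxy]-4,4,7a-trimethyl-2,4,5,6,7,7a-hexahydro-1-benzofuran-2-yl}but-2-en-1-ol
Conditions: AuCl3 (2 mol%), THF, 0 °C → rt, dark
Reagents that add atoms: none
Why: AuCl3 (trivalent gold) binds the C7=C8 π bond, which lies in the plane of the exocyclic double bond, on the flank remote from the C5 hydroxyl; the hydroxyl oxygen attacks C8 from the near flank (anti oxyauration) to give a C7-aurated dihydrofuran, and protodeauration at C7 frees AuCl3 and leaves the C6=C7 alkene. The closest known reaction type is the gold- or silver-catalysed cycloisomerisation of α-hydroxyallenes to 2,5-dihydrofurans with axis-to-centre chirality transfer. Ring B closes in the 5-endo-trig mode. The new stereocentre C8 is controlled by the allene axis together with the fixed C5 centre: the O–C8 bond forms in the ring plane while H-8 and C9 stay below and above it, so the S axis of 12 places the chain trans to the C5 methyl group, which is 8R. The step needs strictly anti addition and no ionisation at C8 before or after closure; a small ligand-free catalyst that fits beside the C1 methyl groups, the donor solvent THF, low temperature and short contact time serve this. The tertiary hydroxyl is held beside the allene by ring A once that ring adopts the conformer with the C5–O bond in the allene plane, and the primary hydroxyl cannot reach the allene across the E alkene. Capture by oxygen should outrun carbocyclisation of the vinylallene.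

Step 11
Reactants: 13 (2E)-3-{(2R,6S,7aR)-6-[(tert-butyldimethylsilyl)oxy]-4,4,7a-trimethyl-2,4,5,6,7,7a-hexahydro-1-benzofuran-2-yl}but-2-en-1-ol
Product: 15 {(2E)-3-[(2R,6S,7aR)-6-(tert-butyldimethylsilyloxy)-4,4,7a-trimethyl-2,4,5,6,7,7a-hexahydro-1-benzofuran-2-yl]but-2-en-1-yl}triphenylphosphonium bromide, via allylic bromide 14 (not isolated)
Conditions: CBr4, PPh3, 2,6-lutidine (0.2 equiv), CH2Cl2, 0 °C; then PPh3, CH2Cl2/MeCN, rt
Reagents that add atoms: carbon tetrabromide, BrC(Br)(Br)Br; triphenylphosphine, c1ccc(cc1)P(c1ccccc1)c1ccccc1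
Why: Appel bromination (SN2 at the primary allylic carbon) followed by quaternisation of PPh3 by the allylic bromide; no Brønsted acid is generated, so the C8 ether should not ionise, and the E geometry of C9=C10 is retained.

Step 12
Reactants: 15 {(2E)-3-[(2R,6S,7aR)-6-(tert-butyldimethylsilyloxy)-4,4,7a-trimethyl-2,4,5,6,7,7a-hexahydro-1-benzofuran-2-yl]but-2-en-1-yl}triphenylphosphonium bromide; 16 (2E,4E,6E)-2,7-dimethylocta-2,4,6-trienedial
Product: 18 (2E,4E,6E,8E,10E)-11-{(2R,6S,7aR)-6-[(tert-butyldimethylsilyl)oxy]-4,4,7a-trimethyl-2,4,5,6,7,7a-hexahydro-1-benzofuran-2-yl}-2,7-dimethyldodeca-2,4,6,8,10-pentaenal, via phosphorus ylide 17 (not isolated)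
Conditions: 16 (3 equiv), NaOMe, CH2Cl2/MeOH, 0 °C → rt; then EtOAc, 60 °C, dark
Reagents that add atoms: none
Why: Wittig olefination; NaOMe generates the allylic ylide in the presence of excess dial, so it is consumed as it forms and mono-olefination should dominate. The C11=C12 bond is expected as an E/Z mixture in which the hindered 11Z isomer (C13 methyl against H-10) equilibrates to E on warming; no stereocentre is involved.

Step 13
Reactants: 18 (2E,4E,6E,8E,10E)-11-{(2R,6S,7aR)-6-[(tert-butyldimethylsilyl)oxy]-4,4,7a-trimethyl-2,4,5,6,7,7a-hexahydro-1-benzofuran-2-yl}-2,7-dimethyldodeca-2,4,6,8,10-pentaenal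
Product: 19 (2E,4E,6E,8E,10E)-11-{(2R,6S,7aR)-6-[(tert-butyldimethylsilyl)oxy]-4,4,7a-trimethyl-2,4,5,6,7,7a-hexahydro-1-benzofuran-2-yl}-2,7-dimethyldodeca-2,4,6,8,10-pentaen-1-ol
Conditions: NaBH4, MeOH/THF, 0 °C
Reagents that add atoms: none
Why: 1,2-Reduction of the polyenal to the primary allylic alcohol by NaBH4; the medium is basic, so C8 is safe.

Step 14
Reactants: 19 (2E,4E,6E,8E,10E)-11-{(2R,6S,7aR)-6-[(tert-butyldimethylsilyl)oxy]-4,4,7a-trimethyl-2,4,5,6,7,7a-hexahydro-1-benzofuran-2-yl}-2,7-dimethyldodeca-2,4,6,8,10-pentaen-1-ol
Product: 20 (2E,4E,6E,8E,10E)-11-[(2R,6S,7aR)-6-hydroxy-4,4,7a-trimethyl-2,4,5,6,7,7a-hexahydro-1-benzofuran-2-yl]-2,7-dimethyldodeca-2,4,6,8,10-pentaen-1-ol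
Conditions: Bu4NF, THF, rt, dark; chromatography on base-washed silica
Reagents that add atoms: none
Why: Fluoride cleavage of the secondary silyl ether, driven by Si–F bond formation; the conditions are basic and should leave the C8 ether and the polyene untouched.

## Compound list

1 | (4R,6R)-4-hydroxy-2,2,6-trimethylcyclohexan-1-one ((4R,6R)-actinol) | C[C@@H]1C[C@@H](O)CC(C)(C)C1=O | starting material
2 | (4R,6R)-4-[(tert-butyldimethylsilyl)oxy]-2,2,6-trimethylcyclohexan-1-one | C[C@@H]1C[C@@H](O[Si](C)(C)C(C)(C)C)CC(C)(C)C1=O | intermediate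
3 | lithium (4R)-4-[(tert-butyldimethylsilyl)oxy]-2,6,6-trimethylcyclohex-1-en-1-olate | [Li+].CC1=C([O-])C(C)(C)C[C@H](O[Si](C)(C)C(C)(C)C)C1 | intermediate (not isolated)
4 | (4R)-4-[(tert-butyldimethylsilyl)oxy]-2,6,6-trimethylcyclohex-1-en-1-yl trifluoromethanesulfonate | CC1=C(OS(=O)(=O)C(F)(F)F)C(C)(C)C[C@H](O[Si](C)(C)C(C)(C)C)C1 | intermediate
5 | methyl (4R)-4-[(tert-butyldimethylsilyl)oxy]-2,6,6-trimethylcyclohex-1-ene-1-carboxylate | COC(=O)C1=C(C)C[C@@H](O[Si](C)(C)C(C)(C)C)CC1(C)C | intermediate
6 | {(4R)-4-[(tert-butyldimethylsilyl)oxy]-2,6,6-trimethylcyclohex-1-en-1-yl}methanol | OCC1=C(C)C[C@@H](O[Si](C)(C)C(C)(C)C)CC1(C)C | intermediate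
7 | {(1R,4S,6R)-4-[(tert-butyldimethylsilyl)oxy]-2,2,6-trimethyl-7-oxabicyclo[4.1.0]heptan-1-yl}methanol (oxirane oxygen trans to the silyloxy group) | OC[C@@]12O[C@]1(C)C[C@@H](O[Si](C)(C)C(C)(C)C)CC2(C)C | intermediate
8 | (1S,4S,6R)-4-[(tert-butyldimethylsilyl)oxy]-2,2,6-trimethyl-7-oxabicyclo[4.1.0]heptane-1-carbaldehyde | O=C[C@@]12O[C@]1(C)C[C@@H](O[Si](C)(C)C(C)(C)C)CC2(C)C | intermediate
9 | (1R,4S,6R)-4-[(tert-butyldimethylsilyl)oxy]-1-ethynyl-2,2,6-trimethyl-7-oxabicyclo[4.1.0]heptane | C#C[C@@]12O[C@]1(C)C[C@@H](O[Si](C)(C)C(C)(C)C)CC2(C)C | intermediate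
10 | (E)-3-iodobut-2-en-1-ol | OC/C=C(\C)I | starting material
11 | (2E)-5-{(1R,4S,6R)-4-[(tert-butyldimethylsilyl)oxy]-2,2,6-trimethyl-7-oxabicyclo[4.1.0]heptan-1-yl}-3-methylpent-2-en-4-yn-1-ol | OC/C=C(\C)C#C[C@@]12O[C@]1(C)C[C@@H](O[Si](C)(C)C(C)(C)C)CC2(C)C | intermediate
12 | (2E)-5-{(2R,4S)-4-[(tert-butyldimethylsilyl)oxy]-2-hydroxy-2,6,6-trimethylcyclohexylidene}-3-methylpenta-2,4-dien-1-ol, S-configured allene axis (H-8 on the face of the C5 methyl group, C9 on the face of the C5 hydroxyl) | OC/C=C(\C)C([H])=[C@]=C1C(C)(C)C[C@H](O[Si](C)(C)C(C)(C)C)C[C@@]1(C)O | intermediate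
13 | (2E)-3-{(2R,6S,7aR)-6-[(tert-butyldimethylsilyl)oxy]-4,4,7a-trimethyl-2,4,5,6,7,7a-hexahydro-1-benzofuran-2-yl}but-2-en-1-ol | OC/C=C(\C)[C@H]1C=C2C(C)(C)C[C@H](O[Si](C)(C)C(C)(C)C)C[C@@]2(C)O1 | intermediate
14 | (2R,6S,7aR)-2-[(2E)-4-bromobut-2-en-2-yl]-6-[(tert-butyldimethylsilyl)oxy]-4,4,7a-trimethyl-2,4,5,6,7,7a-hexahydro-1-benzofuran | BrC/C=C(\C)[C@H]1C=C2C(C)(C)C[C@H](O[Si](C)(C)C(C)(C)C)C[C@@]2(C)O1 | intermediate (not isolated)
15 | {(2E)-3-[(2R,6S,7aR)-6-(tert-butyldimethylsilyloxy)-4,4,7a-trimethyl-2,4,5,6,7,7a-hexahydro-1-benzofuran-2-yl]but-2-en-1-yl}triphenylphosphonium bromide | [Br-].c1ccccc1[P+](c1ccccc1)(c1ccccc1)C/C=C(\C)[C@H]1C=C2C(C)(C)C[C@H](O[Si](C)(C)C(C)(C)C)C[C@@]2(C)O1 | intermediate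
16 | (2E,4E,6E)-2,7-dimethylocta-2,4,6-trienedial | CC(/C=O)=C\C=C\C=C(/C)C=O | starting material
17 | {(2E)-3-[(2R,6S,7aR)-6-(tert-butyldimethylsilyloxy)-4,4,7a-trimethyl-2,4,5,6,7,7a-hexahydro-1-benzofuran-2-yl]but-2-en-1-ylidene}triphenylphosphorane (ylide) | c1ccccc1[P+](c1ccccc1)(c1ccccc1)[CH-]/C=C(\C)[C@H]1C=C2C(C)(C)C[C@H](O[Si](C)(C)C(C)(C)C)C[C@@]2(C)O1 | intermediate (not isolated)
18 | (2E,4E,6E,8E,10E)-11-{(2R,6S,7aR)-6-[(tert-butyldimethylsilyl)oxy]-4,4,7a-trimethyl-2,4,5,6,7,7a-hexahydro-1-benzofuran-2-yl}-2,7-dimethyldodeca-2,4,6,8,10-pentaenal | CC(/C=C/C=C(\C)[C@H]1C=C2C(C)(C)C[C@H](O[Si](C)(C)C(C)(C)C)C[C@@]2(C)O1)=C\C=C\C=C(/C)C=O | intermediate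
19 | (2E,4E,6E,8E,10E)-11-{(2R,6S,7aR)-6-[(tert-butyldimethylsilyl)oxy]-4,4,7a-trimethyl-2,4,5,6,7,7a-hexahydro-1-benzofuran-2-yl}-2,7-dimethyldodeca-2,4,6,8,10-pentaen-1-ol | CC(/C=C/C=C(\C)[C@H]1C=C2C(C)(C)C[C@H](O[Si](C)(C)C(C)(C)C)C[C@@]2(C)O1)=C\C=C\C=C(/C)CO | intermediate
20 | (2E,4E,6E,8E,10E)-11-[(2R,6S,7aR)-6-hydroxy-4,4,7a-trimethyl-2,4,5,6,7,7a-hexahydro-1-benzofuran-2-yl]-2,7-dimethyldodeca-2,4,6,8,10-pentaen-1-ol ((3S,5R,8R)-5,8-epoxy-5,8-dihydro-12'-apo-β-carotene-3,12'-diol) | CC(/C=C/C=C(\C)[C@H]1C=C2C(C)(C)C[C@H](O)C[C@@]2(C)O1)=C\C=C\C=C(/C)CO | target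

## Step count and least certain steps

Total step count: 14. Longest linear sequence: 14 steps, from 1 to 20; 10 and 16 enter as purchased fragments.

**Step 10 (key step).**
- What may go wrong: partial loss of the axis-to-centre transfer through gold- or acid-induced ionisation at the doubly allylic C8 of the product, or through epimerisation of the allene before closure. Turnover may be slow, because the reactive conformer of ring A places the C3 oxygen, the C5 methyl and one C1 methyl axial and the metal must sit beside the C1 methyl groups. Carbocyclisation of the vinylallene may compete.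
- Fallback: starting from 12, iodoetherification with N-iodosuccinimide in CH2Cl2 at low temperature (also an anti, 5-endo, stereospecific closure, but through an iodonium ion instead of a metal complex) should give the 7-iodo dihydrofuran F1. Hydrodeiodination with Bu3SnH and Pd(PPh3)4 then returns to the route at 13.

**Step 9.**
- What may go wrong: erosion of stereospecificity by exchange of palladium on the allenylpalladium intermediate, which would scramble the axis. Hydride transfer to the propargylic position, or reduction of the product, may also occur.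
- Fallback: starting from 11, open the oxirane with iBu2AlH, which is expected to deliver hydride on the oxygen face and give the axis epimer F2. Cyclise it under the conditions of step 10 to the C8 epimer F3. Then equilibrate C8 with a trace of pyridinium p-toluenesulfonate, separate 13 from F3 and recycle F3. This replaces stereospecific relay by thermodynamic equilibration and separation, and comes back at 13.

**Step 12.**
- What may go wrong: opening of ring B in the ylide by vinylogous β-elimination of the C8 alkoxide (the carbanion is delocalised to C9, next to C8), with reclosure that no longer respects the C8 configuration. Double olefination of the dial and incomplete equilibration of the 11Z isomer are further risks.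
- Fallback: reverse the polarity so that the ring piece is the electrophile. Starting from 13, oxidation with MnO2 should give the enal F4. A Horner–Wadsworth–Emmons reaction with the C10 phosphonate ester F5 (NaH, THF) should give the C25 ester F6. Reduction of F6 with iBu2AlH comes back to the route at 19.

**Step 5.**
- What may go wrong: poor facial selectivity if the ring's own bias (approach anti to the axial C1 methyl, on the face of the silyloxy group) opposes the tartrate, and slow turnover at the hindered tetrasubstituted alkene.
- Fallback: use that same bias through a bromohydrin. Starting from 6, N-bromosuccinimide in aqueous THF should place bromine on the intrinsically preferred face and water on the other, giving the bromohydrin F7. K2CO3 in MeOH then closes F7 with inversion to the oxirane on the face anti to the silyloxy group, coming back at 7.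

## Further compounds

F1 | step 10 | (2E)-3-{(2S,6S,7aR)-6-[(tert-butyldimethylsilyl)oxy]-3-iodo-4,4,7a-trimethyl-2,4,5,6,7,7a-hexahydro-1-benzofuran-2-yl}but-2-en-1-ol (same spatial arrangement as 13, iodine at C7) | OC/C=C(\C)[C@H]1C(I)=C2C(C)(C)C[C@H](O[Si](C)(C)C(C)(C)C)C[C@@]2(C)O1
F2 | step 9 | axis epimer of 12 (R-configured allene axis, H-8 on the face of the C5 hydroxyl) | OC/C=C(\C)C([H])=[C@@]=C1C(C)(C)C[C@H](O[Si](C)(C)C(C)(C)C)C[C@@]1(C)O
F3 | step 9 | C8 epimer of 13, (2E)-3-{(2S,6S,7aR)-6-[(tert-butyldimethylsilyl)oxy]-4,4,7a-trimethyl-2,4,5,6,7,7a-hexahydro-1-benzofuran-2-yl}but-2-en-1-ol | OC/C=C(\C)[C@@H]1C=C2C(C)(C)C[C@H](O[Si](C)(C)C(C)(C)C)C[C@@]2(C)O1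
F4 | step 12 | (2E)-3-{(2R,6S,7aR)-6-[(tert-butyldimethylsilyl)oxy]-4,4,7a-trimethyl-2,4,5,6,7,7a-hexahydro-1-benzofuran-2-yl}but-2-enal | O=C/C=C(\C)[C@H]1C=C2C(C)(C)C[C@H](O[Si](C)(C)C(C)(C)C)C[C@@]2(C)O1
F5 | step 12 | ethyl (2E,4E,6E)-8-(diethoxyphosphoryl)-2,7-dimethylocta-2,4,6-trienoate | CC(/CP(=O)(OCC)OCC)=C\C=C\C=C(/C)C(=O)OCC
F6 | step 12 | ethyl (2E,4E,6E,8E,10E)-11-{(2R,6S,7aR)-6-[(tert-butyldimethylsilyl)oxy]-4,4,7a-trimethyl-2,4,5,6,7,7a-hexahydro-1-benzofuran-2-yl}-2,7-dimethyldodeca-2,4,6,8,10-pentaenoate | CC(/C=C/C=C(\C)[C@H]1C=C2C(C)(C)C[C@H](O[Si](C)(C)C(C)(C)C)C[C@@]2(C)O1)=C\C=C\C=C(/C)C(=O)OCC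
F7 | step 5 | bromohydrin of 6: 2-bromo-2-(hydroxymethyl)-5-[(tert-butyldimethylsilyl)oxy]-1,3,3-trimethylcyclohexan-1-ol, bromine cis and tertiary hydroxyl trans to the silyloxy group | OC[C@@]1(Br)C(C)(C)C[C@H](O[Si](C)(C)C(C)(C)C)C[C@@]1(C)O
A1 | alternative 1 | cis-fused 6,7-dihydro bicyclic lactone, 4-methoxybenzyl ether | O=C1C[C@H]2C(C)(C)C[C@H](OCc3ccc(OC)cc3)C[C@@]2(C)O1
A2 | alternative 1 | 5-methyl-5-[2-(4-methoxybenzyloxy)-4-methylpent-4-en-1-yl]furan-2(5H)-one | C=C(C)C[C@H](OCc1ccc(OC)cc1)C[C@@]1(C)OC(=O)C=C1
A3 | alternative 2 | 7-trimethylsilyl-3-epi-loliolide tert-butyldimethylsilyl ether | O=C1C([Si](C)(C)C)=C2C(C)(C)C[C@@H](O[Si](C)(C)C(C)(C)C)C[C@@]2(C)O1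
A4 | alternative 2 | 4-[(tert-butyldimethylsilyl)oxy]-6,6-dimethyl-8-(trimethylsilyl)oct-7-yn-2-one | CC(=O)C[C@H](O[Si](C)(C)C(C)(C)C)CC(C)(C)C#C[Si](C)(C)C
A5 | alternative 3 | silylated C15 furanoid ethyl ester | CCOC(=O)/C=C(\C)[C@H]1C=C2C(C)(C)C[C@H](O[Si](C)(C)C(C)(C)C)C[C@@]2(C)O1
A6 | alternative 3 | ethyl (2E)-3-{trans-3-[4-(tert-butyldimethylsilyloxy)-2,6,6-trimethylcyclohex-1-en-1-yl]oxiran-2-yl}but-2-enoate | CCOC(=O)/C=C(\C)[C@@H]1O[C@H]1C1=C(C)C[C@@H](O[Si](C)(C)C(C)(C)C)CC1(C)C
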